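# Kaempferide 3-O-sulfate by Auwers ring expansion of a bis-tosylated aurone

## The problem

Kaempferide 3-O-sulfate (10) is a flavone. An oxygen-rich benzene ring A (oxygens on C5 and C7, O1 on C8a) is fused to a 4-pyranone ring C, which carries a 4-methoxyphenyl ring B on C2 and the sulfate on O3. There is no stereocentre, so the task lies in oxidation level, regiochemistry and the order of events.

Ring C must be formed at the flavonol level, with an oxygen on C3. The usual oxidative closure of a 2'-hydroxychalcone (Algar–Flynn–Oyamada) is known to be diverted toward five-membered benzofuranones when the position that becomes C5 is substituted.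

The sulfate must sit on O3 alone, although O7 is the more reactive phenol and O5 is chelated to the C4 carbonyl. O7 therefore has to be masked while O3 is free.

The aryl sulfate monoester is the fragile group. As its anion it tolerates base, but it is cleaved by acid and by its own acidity in the free form. It must come late, every later step must be basic or neutral, and the methyl ether on ring B excludes Lewis-acid deprotections.

Ring A is a phloroglucinol nucleus and is attacked by electrophiles unless its oxygens carry electron-withdrawing groups.

The feature that opens the route is that O1, C2 and C3 of ring C map onto an aurone. The benzylidene carbon of a 2-benzylidenebenzofuran-3-one becomes C2, the furanone C2 becomes C3 with its hydroxyl, and the furanone oxygen becomes O1 after moving from one carbon to the other. The five-membered ring that the C5 substituent favours can thus be widened by one atom into ring C.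

## Retrosynthesis

**Acid 10 from salt 9.** No skeletal bond is cut; the O–H of the hydrogen sulfate in 10 is exchanged for the potassium ion of 9. Making the free acid last is preferred because a flavonol hydrogen sulfate catalyses its own hydrolysis, whereas 9 can be purified and stored. The precursor is the same molecule in its stable form. The forward step needs a strong-acid cation exchanger and cold, brief handling.

**Salt 9 from bis-sulfonate 8.** The two ArO–S bonds of the 4-methylbenzenesulfonates on O5 and O7 are cut. Benzyl ethers would make this a neutral hydrogenolysis, but they would leave ring A electron-rich during the bromination of the key step. Acyl groups would not survive its alkali. Sulfonates deactivate ring A, should tolerate cold dilute hydroxide, and are cleaved by hot hydroxide, to which a sulfate monoester anion is inert. Precursor 8 differs from 9 only in these masks. The forward step must hydrolyse two neutral sulfonates and leave the charged sulfate alone.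

**Sulfate 8 from flavonol 7.** The O3–S bond of the sulfate is cut. Sulfating after ring construction and before unmasking is the only order in which O3 is the sole free hydroxyl. After unmasking, O7 would react first; before ring construction, the sulfate would meet bromine and HBr. Precursor 7 is a neutral flavonol that can be chromatographed. The forward step asks an SO3–amine complex to esterify an enolic, hydrogen-bonded hydroxyl.

**Flavonol 7 from aurone 5 through dibromide 6.** The O1–C2 bond of ring C is cut, O1 is reattached to the neighbouring carbon, and the C3 hydroxyl is removed. Ring C contracts to a five-membered furanone and C2 becomes a benzylidene carbon.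

- Against cutting C3–C4 or C4–C4a, or assembling ring A, this cut keeps the whole carbon skeleton and leads to a precursor one condensation away from bought materials.
- Against an oxidative chalcone closure, it uses the preference of 5-substituted systems for the five-membered ring.
- Precursor 5 has no C3 oxygen and no stereochemical feature except an alkene geometry that is consumed.
- The forward reaction must add bromine to the exocyclic alkene (giving 6), then let hydroxide substitute at the furanone C2, open the ring, and let the phenoxide close on the benzylic carbon, all without touching the sulfonates.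

**Aurone 5 from diol 3 and sulfonyl chloride 4.** Two ArO–S bonds are cut, so two equivalents of 4 are consumed, one for each phenol of 3. The sulfonates go on after the condensation because that step uses hot alkali, which they would not survive, and because the condensation of the unprotected ketone is the established one. The tosyl group from 4 is preferred to mesyl, whose acidic α-hydrogens make it more base-labile. The forward step is a double O-sulfonylation with no competing nucleophile.

**Diol 3 from benzofuranone 1 and aldehyde 2.** The exocyclic C=C bond is cut, an aldol disconnection that separates ring A with its furanone from ring B with its one-carbon link. No other cut gives two bought compounds in one step. The forward reaction must condense the single enolisable methylene of 1 with the non-enolisable aldehyde 2 and give the thermodynamic Z alkene.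

## Roads not taken

**Alternative 1:** The cut is the C3–C4 bond of ring C.

- **Forward key step.** The dialdehyde A2, 2-[3,5-bis(benzyloxy)-2-formylphenoxy]-2-(4-methoxyphenyl)acetaldehyde, is treated with an azolium-derived carbene and an amine base. The aliphatic aldehyde becomes an acyl anion equivalent (Breslow intermediate) that adds to the aryl aldehyde in a 6-exo-trig closure. The product is the acyloin A1, 5,7-bis(benzyloxy)-4-hydroxy-2-(4-methoxyphenyl)chroman-3-one, as a racemic diastereomer mixture.
- **Merits.** The C–C bond formation is catalytic, mild and halogen-free. The benzyl ethers would allow a neutral hydrogenolysis after sulfation.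
- **Weak points.**
  - A1 is one oxidation level too low; a further oxidation to the flavonol A3, 5,7-bis(benzyloxy)-3-hydroxy-2-(4-methoxyphenyl)-4H-chromen-4-one, is needed before sulfation.
  - A2 is an α-aryl-α-aryloxy aldehyde with a very acidic α-hydrogen. Under the basic conditions its enolate can attack the neighbouring formyl group in a 5-exo aldol closure to a benzofuran (Rap–Stoermer-type), or self-condense.
  - The acceptor is a 2,4,6-trioxygenated benzaldehyde, hindered and among the least electrophilic aryl aldehydes.
  - A2 itself needs several steps from a protected salicylaldehyde.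
- **Comparison.** This road is better in one respect: its benzyl groups avoid both bromine and the hot alkali of the last deprotection. Against that, the chosen plan has six steps from three bought compounds, arrives at the flavonol level directly, and needs no fragile aldehyde.

**Alternative 2:** The cut removes ring A altogether (C5–C6, C7–C8 and C4a–C5).

- **Forward key step.** Wolff rearrangement of the pyranone diazo ketone A5, 2-diazo-1-[5-(benzyloxy)-6-(4-methoxyphenyl)-4-oxo-4H-pyran-2-yl]ethan-1-one, gives a vinylketene. This adds the silyl ynol ether A6, (triisopropylsilyloxy)ethyne, in a [2+2] cycloaddition. Four-electron ring opening of the cyclobutenone and six-electron closure onto the pyranone C–H carbon then form the phenol A4, 3-(benzyloxy)-5-hydroxy-2-(4-methoxyphenyl)-7-(triisopropylsilyloxy)-4H-chromen-4-one. The ketene carbon becomes C5 with its free hydroxyl and the silyloxy carbon becomes C7.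
- **Merits.** Regiochemistry follows from the polarity of ketene and ynol ether. A4 has all three oxygens differentiated (O5 free but chelated, O7 silylated, O3 benzylated), so the endgame would be hydrogenolysis, sulfation and fluoride, with no hydroxide.
- **Weak points.**
  - The sequence builds the one part of the target that can be bought as a finished ring system.
  - A5 requires a 6-aryl-5-alkoxy-4-pyranone-2-carboxylic acid, a C-arylation of a pyranone and a diazoalkane acylation.
  - A6 must be prepared and is sensitive.
  - The key step is photochemical, and its vinyl partner is an electron-poor pyranone double bond.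
- **Comparison.** The protecting-group pattern of A4 is superior to that of the chosen plan, which has to distinguish sulfonate from sulfate by charge alone. The chosen plan sets against it roughly half the step count, no diazo compound and no photochemistry.

**Alternative 3:** The cut is the C4–C4a bond.

- **Forward key step.** The acrylic acid A8, (E)-2-(allyloxy)-3-[3,5-bis(benzyloxy)phenoxy]-3-(4-methoxyphenyl)prop-2-enoic acid, is activated as a mixed anhydride with a perfluorinated acid anhydride. Its acyl carbon attacks the ortho carbon of the aryloxy ring (intramolecular Friedel–Crafts acylation) to give A7, 3-(allyloxy)-5,7-bis(benzyloxy)-2-(4-methoxyphenyl)-4H-chromen-4-one.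
- **Merits.** The aryloxy ring is symmetric and very nucleophilic, so the closure has no regiochemical issue. Allyl and benzyl are orthogonal: Pd(PPh3)4-catalysed allyl transfer would free O3 alone to give A3, then sulfation and hydrogenolysis would finish. This is the cleanest endgame of all the routes.
- **Weak points.**
  - A8 is a tetrasubstituted enol ether acid whose carboxyl and aryloxy groups must be cis. Making it takes several steps and relies on geometric control or on equilibration in acid.
  - Its allyl vinyl ether unit can undergo Claisen rearrangement on warming.
  - The strongly acidic acylating medium can strip or migrate benzyl groups on the activated ring and acylate it intermolecularly.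
- **Comparison.** Its endgame is better than that of the chosen plan. The chosen plan answers with a shorter sequence, a bought ring A–furanone unit, and no alkene geometry to control.

Key step: step 3

Remark: the target is taken as the free hydrogen sulfate (the neutral acid as drawn); its potassium salt 9 is the form in which the compound is purified and stored.

Remark: forms of a numbered compound that differ only in protonation state or counter-ion before work-up (phenoxides in alkali, the pyridinium form of the sulfate) are not numbered separately.

## Route

Step 1
Reactants: 1 4,6-dihydroxybenzofuran-3(2H)-one; 2 4-methoxybenzaldehyde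
Product: 3 (Z)-4,6-dihydroxy-2-(4-methoxybenzylidene)benzofuran-3(2H)-one
Conditions: KOH (50% aq), MeOH, 60 °C; then HCl (aq), 0 °C
Reagents that add atoms: none
Why: Base-mediated aldol condensation (standard aurone synthesis): the C2 methylene of 1 is the only enolisable position and 2 cannot enolise, so only one cross-condensation is possible, and E1cB loss of water gives the conjugated benzylidene. No stereocentre forms; the alkene is expected as the thermodynamic Z isomer, with the aryl group on the side of O1 and away from the C3 carbonyl.

Step 2
Reactants: 3 (Z)-4,6-dihydroxy-2-(4-methoxybenzylidene)benzofuran-3(2H)-one; 4 4-methylbenzenesulfonyl chloride (two equivalents are consumed, one per phenol)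
Product: 5 (Z)-2-(4-methoxybenzylidene)-3-oxo-2,3-dihydrobenzofuran-4,6-diyl bis(4-methylbenzenesulfonate)
Conditions: TsCl (2.4 equiv), K2CO3 (3 equiv), acetone, reflux
Reagents that add atoms: 4-methylbenzenesulfonyl chloride (the second equivalent of 4, which sulfonylates the second phenol), Cc1ccc(S(=O)(=O)Cl)cc1
Why: Double O-sulfonylation of phenoxides with an arenesulfonyl chloride: each of the two hydroxyls of 3 is an acidic phenol conjugated with the ketone and takes up one molecule of 4, and no other nucleophilic site is present. The tosyl group has no α-hydrogen (no sulfene pathway), which is why it is preferred to mesyl for a group that must later meet cold alkali.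

Step 3
Reactants: 5 (Z)-2-(4-methoxybenzylidene)-3-oxo-2,3-dihydrobenzofuran-4,6-diyl bis(4-methylbenzenesulfonate)
Product: 7 3-hydroxy-2-(4-methoxyphenyl)-4-oxo-4H-chromene-5,7-diyl bis(4-methylbenzenesulfonate), via aurone dibromide 6 (not isolated)
Conditions: Br2 (1.0 equiv), CHCl3, 0 °C, dark; evaporate; then KOH (0.2 M aq, 3 equiv), THF, 0 °C to rt; then HCl (1 M aq) to pH 3
Reagents that add atoms: bromine, BrBr (its atoms stay only in 6); potassium hydroxide, [K+].[OH-] (source of the oxygen on C3 of 7)
Why: Bromine adds across the exocyclic alkene of 5, the only electron-rich π bond left once ring A carries two sulfonyloxy groups and an acyl group, to give dibromide 6 (a mixture of racemic diastereomers is expected because the 4-methoxybenzyl cation is open; both stereocentres are destroyed later). In cold dilute aqueous KOH, hydroxide replaces the bromide on C2 of the furanone, an α-bromo ether that ionises to an oxygen-stabilised cation, and the resulting hemiketal collapses with cleavage of the old O1–C2 bond to a phenoxide carrying a 1,2-diketone side chain. The phenoxide then displaces the benzylic bromide, which the 4-methoxyphenyl group activates, in a 6-exo-tet closure that forms the new O1–C2 bond and ring C; the chroman-3,4-dione tautomerises to the 3-hydroxychromone 7, so no stereocentre remains and none has to be controlled. The closest known reaction is the Auwers flavonol synthesis from benzylidenecoumaranone dibromides and alkali. Two selectivities are needed: bromine must add to the alkene and not substitute ring A or ring B, which the deactivating sulfonates, one equivalent of Br2 and 0 °C should secure; and hydroxide must attack C2 and not the sulfonate sulfur, which rests on low temperature, dilute base, short contact and an alcohol-free medium, since aryl tosylates normally need hot concentrated alkali to hydrolyse. Closure to the six-membered ring is preferred to return to the five-membered ring because the benzylic carbon bears a leaving group, whereas re-addition of the phenoxide to the C2 carbonyl only regenerates the hemiketal reversibly.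

Step 4
Reactants: 7 3-hydroxy-2-(4-methoxyphenyl)-4-oxo-4H-chromene-5,7-diyl bis(4-methylbenzenesulfonate)
Product: 8 potassium 2-(4-methoxyphenyl)-5,7-bis[(4-methylbenzenesulfonyl)oxy]-4-oxo-4H-chromen-3-yl sulfate
Conditions: SO3·pyridine (5 equiv), pyridine, 50 °C; then KHCO3 (aq), 0 °C
Reagents that add atoms: sulfur trioxide–pyridine complex, O=S(=O)([O-])[n+]1ccccc1; potassium hydrogencarbonate, [K+].OC(=O)[O-]
Why: O-Sulfation with an SO3–amine complex: 7 has a single free hydroxyl, the acidic enolic 3-OH, so no regiochemical question arises, and neither the sulfonates nor the methyl ether react. Exchange to the potassium salt keeps the sulfate monoester as its anion, the form that resists hydrolysis.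

Step 5
Reactants: 8 potassium 2-(4-methoxyphenyl)-5,7-bis[(4-methylbenzenesulfonyl)oxy]-4-oxo-4H-chromen-3-yl sulfate
Product: 9 potassium 5,7-dihydroxy-2-(4-methoxyphenyl)-4-oxo-4H-chromen-3-yl sulfate
Conditions: KOH (6 equiv), H2O/MeOH 3:1, 55 °C; then AcOH to pH 6–7; C18 reverse-phase desalting
Reagents that add atoms: none
Why: Alkaline hydrolysis of aryl sulfonates by attack of hydroxide at sulfur with S–O cleavage; the leaving phenoxides on C7 and C5 are stabilised by the C4 carbonyl. The sulfate monoester is an anion and repels hydroxide, so it should survive, and once the 7-phenoxide has formed the pyranone is shielded from conjugate attack at C2; neutralisation to pH 6–7 restores the phenols without exposing the sulfate to acid.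

Step 6
Reactants: 9 potassium 5,7-dihydroxy-2-(4-methoxyphenyl)-4-oxo-4H-chromen-3-yl sulfate
Product: 10 kaempferide 3-O-sulfate, 5,7-dihydroxy-2-(4-methoxyphenyl)-4-oxo-4H-chromen-3-yl hydrogen sulfate
Conditions: Dowex 50WX8 (H+ form), H2O/MeCN, 0–5 °C; freeze-dry at once
Reagents that add atoms: none
Why: Cation exchange on a sulfonic acid resin replaces K+ by H+; the aryl hydrogen sulfate is a strong acid and elutes as the free acid 10. Low temperature, short contact and immediate freeze-drying limit acid-catalysed S–O hydrolysis of the product.

## Compound list

1 | 4,6-dihydroxybenzofuran-3(2H)-one | O=C1COc2cc(O)cc(O)c21 | starting material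
2 | 4-methoxybenzaldehyde | COc1ccc(C=O)cc1 | starting material
3 | (Z)-4,6-dihydroxy-2-(4-methoxybenzylidene)benzofuran-3(2H)-one | COc1ccc(/C=C2\Oc3cc(O)cc(O)c3C2=O)cc1 | intermediate
4 | 4-methylbenzenesulfonyl chloride (p-toluenesulfonyl chloride) | Cc1ccc(S(=O)(=O)Cl)cc1 | starting material
5 | (Z)-2-(4-methoxybenzylidene)-3-oxo-2,3-dihydrobenzofuran-4,6-diyl bis(4-methylbenzenesulfonate) | COc1ccc(/C=C2\Oc3cc(OS(=O)(=O)c4ccc(C)cc4)cc(OS(=O)(=O)c4ccc(C)cc4)c3C2=O)cc1 | intermediate
6 | 2-bromo-2-[bromo(4-methoxyphenyl)methyl]-3-oxo-2,3-dihydrobenzofuran-4,6-diyl bis(4-methylbenzenesulfonate), racemic, mixture of diastereomers, not isolated | COc1ccc(C(Br)C2(Br)Oc3cc(OS(=O)(=O)c4ccc(C)cc4)cc(OS(=O)(=O)c4ccc(C)cc4)c3C2=O)cc1 | intermediate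
7 | 3-hydroxy-2-(4-methoxyphenyl)-4-oxo-4H-chromene-5,7-diyl bis(4-methylbenzenesulfonate) | COc1ccc(-c2oc3cc(OS(=O)(=O)c4ccc(C)cc4)cc(OS(=O)(=O)c4ccc(C)cc4)c3c(=O)c2O)cc1 | intermediate
8 | potassium 2-(4-methoxyphenyl)-5,7-bis[(4-methylbenzenesulfonyl)oxy]-4-oxo-4H-chromen-3-yl sulfate | COc1ccc(-c2oc3cc(OS(=O)(=O)c4ccc(C)cc4)cc(OS(=O)(=O)c4ccc(C)cc4)c3c(=O)c2OS(=O)(=O)[O-])cc1.[K+] | intermediate
9 | potassium 5,7-dihydroxy-2-(4-methoxyphenyl)-4-oxo-4H-chromen-3-yl sulfate | COc1ccc(-c2oc3cc(O)cc(O)c3c(=O)c2OS(=O)(=O)[O-])cc1.[K+] | intermediate
10 | kaempferide 3-O-sulfate, 5,7-dihydroxy-2-(4-methoxyphenyl)-4-oxo-4H-chromen-3-yl hydrogen sulfate | COc1ccc(-c2oc3cc(O)cc(O)c3c(=O)c2OS(=O)(=O)O)cc1 | target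

## Step count and risk

Total step count: 6. Longest linear sequence: 6 steps (1 → 3 → 5 → 7 → 8 → 9 → 10).

**Step 3 (key step).**

- **Risk.** The most likely failure is a diversion at the dibromide stage. Hydroxide may attack the bromine α to the ketone and expel the benzylic bromide, which returns aurone 5, or HBr may be lost to a bromo-aurone, instead of substitution at C2. The alkaline stage of this reaction is known to depend on the substituents of ring A. Second, hydroxide may attack the sulfonate sulfur, fastest at the sulfonate para to the carbonyl, so that protecting groups are partly lost during the ring expansion.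
- **Fallback.** It sets out from 5 and returns at 7, and uses neither hydroxide nor an α-bromo ketone. Epoxidation of 5 with dimethyldioxirane in acetone, a neutral reaction known for aurones, should give the spiro-epoxide F1. HBr in AcOH/CH2Cl2 at −20 °C should open F1 at the 4-methoxybenzylic carbon to the bromohydrin hemiketal F2, the same 2-hydroxy intermediate through which the alkaline process passes. Et3N in THF at 0 °C should then open the hemiketal and allow the same 6-exo-tet closure and enolisation to 7.

**Step 5.**

- **Risk.** Cleavage of the hindered sulfonate on O5, peri to the carbonyl, may be incomplete at temperatures the sulfate tolerates. If the conditions are forced, hydroxide may open the pyranone at C2 before the 7-phenoxide has formed, or a liberated phenoxide may be methylated by methyl tosylate arising from methoxide.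
- **Fallback.** It sets out from 7 and returns at 9, and changes both the order of events and the protecting group. Both sulfonates are hydrolysed before any sulfate is present (KOH, MeOH/H2O, reflux, then acid), where forcing conditions are harmless, to give kaempferide F3. Benzylation with BnBr (1.05 equiv) and K2CO3 in DMF at rt should take the most acidic, unhindered 7-hydroxyl and give 7-O-benzylkaempferide F4. Sulfation (SO3·pyridine, pyridine; then KHCO3) should occur on O3, since the chelated 5-hydroxyl is inert, to give the potassium 3-sulfate F5. Hydrogenolysis (H2, Pd/C, MeOH/H2O) should remove the benzyl group under neutral conditions and deliver 9.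

**Step 4.**

- **Risk.** Sulfation of the flanked, hydrogen-bonded 3-hydroxyl may be incomplete. SO3 may be lost again during aqueous work-up, because 3-O-sulfates of flavonols are the most labile of the flavonoid sulfates. The amphiphilic salt may also be hard to separate from unreacted 7.
- **Fallback.** It sets out from 7 and returns at 8, and installs the sulfate in masked, neutral form. 2,2,2-Trichloroethyl chlorosulfate with Et3N and DMAP in THF should give the trichloroethyl sulfate diester F6, which can be purified on silica. Reductive fragmentation with Zn and HCO2NH4 in MeOH at rt should give the ammonium sulfate F7. KHCO3 (aq) and evaporation should convert F7 into 8.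

**Step 6.**

- **Risk.** The product may hydrolyse under its own acidity while the aqueous eluate is concentrated (autocatalytic S–O cleavage back to the flavonol).
- **Fallback.** It sets out from 9 and returns at 10, and replaces aqueous ion exchange by a non-aqueous salt metathesis. A suspension of 9 in dry MeCN at 0 °C is treated with one equivalent of HCl in dioxane; KCl should precipitate and be filtered off, and cold evaporation should leave 10 without the free acid ever meeting water. No new compound is made.

## Further compounds

F1 | step 3 | 3'-(4-methoxyphenyl)-3-oxo-3H-spiro[1-benzofuran-2,2'-oxirane]-4,6-diyl bis(4-methylbenzenesulfonate), racemic, aryl group cis to O1 | COc1ccc([C@H]2O[C@@]23Oc2cc(OS(=O)(=O)c4ccc(C)cc4)cc(OS(=O)(=O)c4ccc(C)cc4)c2C3=O)cc1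
F2 | step 3 | 2-[bromo(4-methoxyphenyl)methyl]-2-hydroxy-3-oxo-2,3-dihydrobenzofuran-4,6-diyl bis(4-methylbenzenesulfonate), racemic, mixture of diastereomers | COc1ccc(C(Br)C2(O)Oc3cc(OS(=O)(=O)c4ccc(C)cc4)cc(OS(=O)(=O)c4ccc(C)cc4)c3C2=O)cc1
F3 | step 5 | kaempferide, 3,5,7-trihydroxy-2-(4-methoxyphenyl)-4H-chromen-4-one | COc1ccc(-c2oc3cc(O)cc(O)c3c(=O)c2O)cc1
F4 | step 5 | 7-O-benzylkaempferide, 7-(benzyloxy)-3,5-dihydroxy-2-(4-methoxyphenyl)-4H-chromen-4-one | COc1ccc(-c2oc3cc(OCc4ccccc4)cc(O)c3c(=O)c2O)cc1
F5 | step 5 | potassium 7-(benzyloxy)-5-hydroxy-2-(4-methoxyphenyl)-4-oxo-4H-chromen-3-yl sulfate | COc1ccc(-c2oc3cc(OCc4ccccc4)cc(O)c3c(=O)c2OS(=O)(=O)[O-])cc1.[K+]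
F6 | step 4 | 2-(4-methoxyphenyl)-4-oxo-3-{[(2,2,2-trichloroethoxy)sulfonyl]oxy}-4H-chromene-5,7-diyl bis(4-methylbenzenesulfonate) | COc1ccc(-c2oc3cc(OS(=O)(=O)c4ccc(C)cc4)cc(OS(=O)(=O)c4ccc(C)cc4)c3c(=O)c2OS(=O)(=O)OCC(Cl)(Cl)Cl)cc1
F7 | step 4 | ammonium 2-(4-methoxyphenyl)-5,7-bis[(4-methylbenzenesulfonyl)oxy]-4-oxo-4H-chromen-3-yl sulfate | COc1ccc(-c2oc3cc(OS(=O)(=O)c4ccc(C)cc4)cc(OS(=O)(=O)c4ccc(C)cc4)c3c(=O)c2OS(=O)(=O)[O-])cc1.[NH4+]
F0 | step 6 | none | none
A1 | alternative 1 | 5,7-bis(benzyloxy)-4-hydroxy-2-(4-methoxyphenyl)chroman-3-one, racemic, mixture of diastereomers | COc1ccc(C2Oc3cc(OCc4ccccc4)cc(OCc4ccccc4)c3C(O)C2=O)cc1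
A2 | alternative 1 | 2-[3,5-bis(benzyloxy)-2-formylphenoxy]-2-(4-methoxyphenyl)acetaldehyde, racemic | COc1ccc(C(C=O)Oc2cc(OCc3ccccc3)cc(OCc3ccccc3)c2C=O)cc1
A3 | alternative 1 | 5,7-bis(benzyloxy)-3-hydroxy-2-(4-methoxyphenyl)-4H-chromen-4-one | COc1ccc(-c2oc3cc(OCc4ccccc4)cc(OCc4ccccc4)c3c(=O)c2O)cc1
A4 | alternative 2 | 3-(benzyloxy)-5-hydroxy-2-(4-methoxyphenyl)-7-(triisopropylsilyloxy)-4H-chromen-4-one | COc1ccc(-c2oc3cc(O[Si](C(C)C)(C(C)C)C(C)C)cc(O)c3c(=O)c2OCc2ccccc2)cc1
A5 | alternative 2 | 2-diazo-1-[5-(benzyloxy)-6-(4-methoxyphenyl)-4-oxo-4H-pyran-2-yl]ethan-1-one | COc1ccc(-c2oc(C(=O)C=[N+]=[N-])cc(=O)c2OCc2ccccc2)cc1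
A6 | alternative 2 | (triisopropylsilyloxy)ethyne | C#CO[Si](C(C)C)(C(C)C)C(C)C
A7 | alternative 3 | 3-(allyloxy)-5,7-bis(benzyloxy)-2-(4-methoxyphenyl)-4H-chromen-4-one | C=CCOc1c(-c2ccc(OC)cc2)oc2cc(OCc3ccccc3)cc(OCc3ccccc3)c2c1=O
A8 | alternative 3 | (E)-2-(allyloxy)-3-[3,5-bis(benzyloxy)phenoxy]-3-(4-methoxyphenyl)prop-2-enoic acid | C=CCO/C(C(=O)O)=C(/Oc1cc(OCc2ccccc2)cc(OCc2ccccc2)c1)c1ccc(OC)cc1
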